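**Plan**

- Rings are lettered A (methoxy ring), B (meta-bridged ring), C (free-phenol ring) and D (para-bridged ring). The retrosynthesis first puts one Br on ring C and two Cl on ring D. It then cuts the aryl C–O bond between the ring D oxygen and the ring C carbon ortho to the free OH.
- The open bis-phenol is cut at its two ArCH2–CH2Ar bonds (as stilbene C=C bonds, Wittig) and at the ring A carbon–oxygen bond of the A–O–B ether (SNAr).
- Forward: a Wittig reaction joins ring B to the dibromophenol ring, SNAr adds ring A, and a second Wittig adds the dichlorophenol ring. Diimide then saturates both alkenes and the MOM groups are removed.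
- The only ring formed, the 18-membered macrocycle, closes last by anodic phenol coupling. Hydrogenolysis then strips Br and both Cl.
- Enabling feature: ring C carries its aryloxy oxygen on the carbon ortho to OH and its CH2CH2 bridge para to OH. Its two ortho carbons are therefore equivalent, and a 2,6-dibromophenol can act as acceptor. The ring D oxygen is para to its own bridge, so a 2,6-dichlorophenol can act as donor.
- Stereochemistry: none has to be set.

Key step: step 12

Remark: the target has no stereocentre and is assumed to have no configurationally stable axis or plane, so it is made as a single achiral compound. The E/Z mixtures from the Wittig steps are carried on because both alkenes are saturated in step 10.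

**Route**

Step 1
Reactants: 1 3,5-dibromo-4-hydroxybenzaldehyde
Product: 2 3,5-dibromo-4-(methoxymethoxy)benzaldehyde
Conditions: MOMCl, iPr2NEt, CH2Cl2, 0 °C → rt
Reagents that add atoms: chloromethyl methyl ether, COCCl
Why: O-alkylation of the acidic 2,6-dibromophenol with MOMCl (Williamson-type acetal formation) masks the phenol so that its phenoxide cannot deactivate the aldehyde in the Wittig step, and the acetal should survive base, hydride and diimide.

Step 2
Reactants: 3 3,5-dichloro-4-hydroxybenzaldehyde
Product: 4 3,5-dichloro-4-(methoxymethoxy)benzaldehyde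
Conditions: MOMCl, iPr2NEt, CH2Cl2, 0 °C → rt
Reagents that add atoms: chloromethyl methyl ether, COCCl
Why: The same MOM protection (Williamson-type O-alkylation) applies to the equally acidic 2,6-dichlorophenol.

Step 3
Reactants: 5 3-hydroxybenzyl alcohol
Product: 6 (3-hydroxybenzyl)triphenylphosphonium bromide
Conditions: PPh3·HBr, MeCN, reflux
Reagents that add atoms: triphenylphosphine hydrobromide, Br.c1ccc(cc1)P(c1ccccc1)c1ccccc1
Why: Benzylic alcohols are converted directly into benzylphosphonium bromides by PPh3·HBr (acid-promoted benzylic substitution followed by quaternisation), and the phenol is inert under these conditions.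

Step 4
Reactants: 6 (3-hydroxybenzyl)triphenylphosphonium bromide; 2 3,5-dibromo-4-(methoxymethoxy)benzaldehyde
Product: 8 3-[2-[3,5-dibromo-4-(methoxymethoxy)phenyl]ethenyl]phenol (E/Z mixture), via phenoxide ylide 7 (not isolated)
Conditions: KOtBu (2.1 equiv), THF, 0 °C; then 2, 0 °C → rt; dilute HCl work-up
Reagents that add atoms: none
Why: Wittig olefination, in which two equivalents of base give a phenoxide ylide whose meta oxide is not conjugated with the ylide carbon, so it should add normally to the unhindered, non-enolisable aldehyde while KOtBu leaves the aryl bromides untouched.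

Step 5
Reactants: 8 3-[2-[3,5-dibromo-4-(methoxymethoxy)phenyl]ethenyl]phenol; 9 2-fluoro-3-methoxybenzaldehyde
Product: 10 2-[3-[2-[3,5-dibromo-4-(methoxymethoxy)phenyl]ethenyl]phenoxy]-3-methoxybenzaldehyde (E/Z mixture)
Conditions: K2CO3, DMF, 120 °C
Reagents that add atoms: none
Why: Nucleophilic aromatic substitution, in which the ortho formyl group stabilises the Meisenheimer adduct for fluoride displacement by the phenoxide, while the unactivated aryl bromides and the base-stable MOM acetal should not react.

Step 6
Reactants: 10 2-[3-[2-[3,5-dibromo-4-(methoxymethoxy)phenyl]ethenyl]phenoxy]-3-methoxybenzaldehyde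
Product: 11 [2-[3-[2-[3,5-dibromo-4-(methoxymethoxy)phenyl]ethenyl]phenoxy]-3-methoxyphenyl]methanol (E/Z mixture)
Conditions: NaBH4, MeOH/THF, 0 °C
Reagents that add atoms: none
Why: Borohydride reduction of an aryl aldehyde is chemoselective and leaves the stilbene, aryl bromides and acetal alone.

Step 7
Reactants: 11 [2-[3-[2-[3,5-dibromo-4-(methoxymethoxy)phenyl]ethenyl]phenoxy]-3-methoxyphenyl]methanol
Product: 12 1-(bromomethyl)-2-[3-[2-[3,5-dibromo-4-(methoxymethoxy)phenyl]ethenyl]phenoxy]-3-methoxybenzene (E/Z mixture)
Conditions: CBr4, PPh3, CH2Cl2, 0 °C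
Reagents that add atoms: carbon tetrabromide, BrC(Br)(Br)Br
Why: The Appel reaction converts the benzylic alcohol into the bromide under neutral conditions, so the acid-labile MOM acetal should be kept.

Step 8
Reactants: 12 1-(bromomethyl)-2-[3-[2-[3,5-dibromo-4-(methoxymethoxy)phenyl]ethenyl]phenoxy]-3-methoxybenzene
Product: 13 [2-[3-[2-[3,5-dibromo-4-(methoxymethoxy)phenyl]ethenyl]phenoxy]-3-methoxybenzyl]triphenylphosphonium bromide (E/Z mixture)
Conditions: PPh3, toluene, reflux
Reagents that add atoms: triphenylphosphine, c1ccc(cc1)P(c1ccccc1)c1ccccc1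
Why: SN2 quaternisation of triphenylphosphine by a benzylic bromide is reliable, and the aryl bromides do not react without a metal catalyst.

Step 9
Reactants: 13 [2-[3-[2-[3,5-dibromo-4-(methoxymethoxy)phenyl]ethenyl]phenoxy]-3-methoxybenzyl]triphenylphosphonium bromide; 4 3,5-dichloro-4-(methoxymethoxy)benzaldehyde
Product: 15 1-[2-[3,5-dichloro-4-(methoxymethoxy)phenyl]ethenyl]-2-[3-[2-[3,5-dibromo-4-(methoxymethoxy)phenyl]ethenyl]phenoxy]-3-methoxybenzene (E/Z mixture at both alkenes), via benzylic ylide 14 (not isolated)
Conditions: KOtBu (1.05 equiv), THF, 0 °C; then 4, 0 °C → rt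
Reagents that add atoms: none
Why: Wittig olefination of the semi-stabilised benzylic ylide with an electron-poor, non-enolisable aldehyde should be fast, and the alkene geometry does not matter.

Step 10
Reactants: 15 1-[2-[3,5-dichloro-4-(methoxymethoxy)phenyl]ethenyl]-2-[3-[2-[3,5-dibromo-4-(methoxymethoxy)phenyl]ethenyl]phenoxy]-3-methoxybenzene
Product: 16 1-[2-[3,5-dichloro-4-(methoxymethoxy)phenyl]ethyl]-2-[3-[2-[3,5-dibromo-4-(methoxymethoxy)phenyl]ethyl]phenoxy]-3-methoxybenzene
Conditions: TsNHNH2 (excess, in portions), NaOAc, DME/H2O, reflux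
Reagents that add atoms: none
Why: Diimide generated from tosylhydrazide transfers H2 to C=C bonds in a concerted way and, unlike Pd/H2, leaves aryl C–Br and C–Cl bonds intact, while the acetate buffer protects the MOM groups.

Step 11
Reactants: 16 1-[2-[3,5-dichloro-4-(methoxymethoxy)phenyl]ethyl]-2-[3-[2-[3,5-dibromo-4-(methoxymethoxy)phenyl]ethyl]phenoxy]-3-methoxybenzene
Product: 17 2,6-dibromo-4-[2-[3-[2-[2-(3,5-dichloro-4-hydroxyphenyl)ethyl]-6-methoxyphenoxy]phenyl]ethyl]phenol (seco bis-phenol)
Conditions: conc. HCl (cat.), MeOH/THF, 50 °C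
Reagents that add atoms: none
Why: Acid-catalysed acetal exchange with methanol cleaves both MOM ethers, while the methyl aryl ether and the diaryl ether are stable to dilute acid.

Step 12
Reactants: 17 2,6-dibromo-4-[2-[3-[2-[2-(3,5-dichloro-4-hydroxyphenyl)ethyl]-6-methoxyphenoxy]phenyl]ethyl]phenol
Product: 19 bromo dichloro macrocyclic bis(bibenzyl) diether (18-membered ring; ring C 3-bromo-4-hydroxy-5-aryloxy; ring D 2,6-dichloro-1-aryloxy), via aryloxy dibromodienone 18 (not isolated)
Conditions: constant-current electrolysis (glassy-carbon anode, Pt cathode, undivided cell, ca. 2 F/mol), LiClO4, MeOH, ca. 1 mM, rt; then Zn dust, AcOH, rt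
Reagents that add atoms: none
Why: Two-electron anodic oxidation of the more easily oxidised 2,6-dibromophenol ring gives a phenoxonium ion, the hydroxyl oxygen of the dichlorophenol ring adds to one of its bromine-bearing ortho carbons to give the 6-aryloxy-2,6-dibromocyclohexa-2,4-dienone 18, and zinc in acetic acid then expels the bromide from the sp3 carbon and restores the phenol. The closest known reaction type is the anodic or thallium(III) oxidation of ortho,ortho'-dihalophenols to diaryl ethers with reductive zinc work-up, which has closed isodityrosine-type macrocycles. The single new ring is the 18-membered macrocycle, closed by C–O bond formation through O-attack of a phenol on the ring-bound cation at high dilution. No stereocentre remains, because the quaternary carbon of 18 becomes planar again in the zinc step. The step needs selection of the acceptor ring and O–C over C–C coupling: the bromine ring has the lower oxidation potential and the better leaving group, its two ortho carbons are equivalent, both para positions carry the ethylene bridges, the chlorines block the ortho carbons of the donor ring, and the methoxy diaryl ether ring is oxidised only at higher potential. Methanol capture at the para carbon should be harmless, because that dienone reverts to 17 in the zinc step.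

Step 13
Reactants: 19 bromo dichloro macrocyclic bis(bibenzyl) diether
Product: 20 target macrocycle CNP0309263.0 (ring A 1-methoxy-2-aryloxy-3-alkyl; ring B 1,3-linked; ring C 4-hydroxy-3-aryloxy; ring D 1,4-linked)
Conditions: H2 (1 atm), 10% Pd/C, Et3N, MeOH/EtOAc, rt
Reagents that add atoms: none
Why: Palladium-catalysed hydrogenolysis (hydrodehalogenation) with an amine as HX scavenger removes aryl bromide and aryl chlorides, while the diaryl ethers, the methyl ether and the phenol have no hydrogenolysable benzylic C–O bond.

**Compound list**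

1 | 3,5-dibromo-4-hydroxybenzaldehyde | O=Cc1cc(Br)c(O)c(Br)c1 | starting material
2 | 3,5-dibromo-4-(methoxymethoxy)benzaldehyde | COCOc1c(Br)cc(C=O)cc1Br | intermediate
3 | 3,5-dichloro-4-hydroxybenzaldehyde | O=Cc1cc(Cl)c(O)c(Cl)c1 | starting material
4 | 3,5-dichloro-4-(methoxymethoxy)benzaldehyde | COCOc1c(Cl)cc(C=O)cc1Cl | intermediate
5 | 3-hydroxybenzyl alcohol | OCc1cccc(O)c1 | starting material
6 | (3-hydroxybenzyl)triphenylphosphonium bromide | Oc1cccc(C[P+](c2ccccc2)(c2ccccc2)c2ccccc2)c1.[Br-] | intermediate
7 | potassium 3-[(triphenylphosphoranylidene)methyl]phenolate (phenoxide ylide, not isolated) | [K+].[O-]c1cccc(C=P(c2ccccc2)(c2ccccc2)c2ccccc2)c1 | intermediate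
8 | 3-[2-[3,5-dibromo-4-(methoxymethoxy)phenyl]ethenyl]phenol (E/Z mixture) | COCOc1c(Br)cc(C=Cc2cccc(O)c2)cc1Br | intermediate
9 | 2-fluoro-3-methoxybenzaldehyde | COc1cccc(C=O)c1F | starting material
10 | 2-[3-[2-[3,5-dibromo-4-(methoxymethoxy)phenyl]ethenyl]phenoxy]-3-methoxybenzaldehyde (E/Z mixture) | COc1cccc(C=O)c1Oc1cccc(C=Cc2cc(Br)c(OCOC)c(Br)c2)c1 | intermediate
11 | [2-[3-[2-[3,5-dibromo-4-(methoxymethoxy)phenyl]ethenyl]phenoxy]-3-methoxyphenyl]methanol (E/Z mixture) | COc1cccc(CO)c1Oc1cccc(C=Cc2cc(Br)c(OCOC)c(Br)c2)c1 | intermediate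
12 | 1-(bromomethyl)-2-[3-[2-[3,5-dibromo-4-(methoxymethoxy)phenyl]ethenyl]phenoxy]-3-methoxybenzene (E/Z mixture) | COc1cccc(CBr)c1Oc1cccc(C=Cc2cc(Br)c(OCOC)c(Br)c2)c1 | intermediate
13 | [2-[3-[2-[3,5-dibromo-4-(methoxymethoxy)phenyl]ethenyl]phenoxy]-3-methoxybenzyl]triphenylphosphonium bromide (E/Z mixture) | COc1cccc(C[P+](c2ccccc2)(c2ccccc2)c2ccccc2)c1Oc1cccc(C=Cc2cc(Br)c(OCOC)c(Br)c2)c1.[Br-] | intermediate
14 | benzylic ylide of 13, [2-(3-substituted phenoxy)-3-methoxyphenyl]methylidene-triphenylphosphorane (not isolated) | COc1cccc(C=P(c2ccccc2)(c2ccccc2)c2ccccc2)c1Oc1cccc(C=Cc2cc(Br)c(OCOC)c(Br)c2)c1 | intermediate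
15 | 1-[2-[3,5-dichloro-4-(methoxymethoxy)phenyl]ethenyl]-2-[3-[2-[3,5-dibromo-4-(methoxymethoxy)phenyl]ethenyl]phenoxy]-3-methoxybenzene (bis-stilbene, E/Z mixture at both alkenes) | COc1cccc(C=Cc2cc(Cl)c(OCOC)c(Cl)c2)c1Oc1cccc(C=Cc2cc(Br)c(OCOC)c(Br)c2)c1 | intermediate
16 | 1-[2-[3,5-dichloro-4-(methoxymethoxy)phenyl]ethyl]-2-[3-[2-[3,5-dibromo-4-(methoxymethoxy)phenyl]ethyl]phenoxy]-3-methoxybenzene | COc1cccc(CCc2cc(Cl)c(OCOC)c(Cl)c2)c1Oc1cccc(CCc2cc(Br)c(OCOC)c(Br)c2)c1 | intermediate
17 | 2,6-dibromo-4-[2-[3-[2-[2-(3,5-dichloro-4-hydroxyphenyl)ethyl]-6-methoxyphenoxy]phenyl]ethyl]phenol (seco bis-phenol) | COc1cccc(CCc2cc(Cl)c(O)c(Cl)c2)c1Oc1cccc(CCc2cc(Br)c(O)c(Br)c2)c1 | intermediate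
18 | macrocyclic 6-aryloxy-2,6-dibromocyclohexa-2,4-dienone (ring C dearomatised, the ring D oxygen on the sp3 carbon that also bears Br; racemic, not isolated) | COc1cccc2c1Oc1cccc(c1)CCC1=CC(Br)(Oc3c(Cl)cc(CC2)cc3Cl)C(=O)C(Br)=C1 | intermediate
19 | bromo dichloro macrocyclic bis(bibenzyl) diether (ring C 3-bromo-4-hydroxy-5-aryloxy, ring D 2,6-dichloro) | COc1cccc2c1Oc1cccc(c1)CCc1cc(Br)c(O)c(c1)Oc1c(Cl)cc(cc1Cl)CC2 | intermediate
20 | CNP0309263.0, 18-membered macrocyclic bis(bibenzyl) diether with OMe on ring A and OH on ring C | COc1cccc2c1Oc1cccc(c1)CCc1ccc(O)c(c1)Oc1ccc(cc1)CC2 | target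

**Step count**

Total: 13 steps. Longest linear sequence: 11 steps (5 → 20 through steps 3 to 13; the branch from 1 is equally long).

**Steps most likely to fail**

1. Step 12. Intermolecular phenol coupling and oligomerisation at the anode may outrun the 18-membered closure, or the two halophenol rings may be oxidised without discrimination. The fallback closes the same aryl C–O bond by copper-catalysed intramolecular Ullmann etherification. It sets out from ylide 14 (made from 13 as in step 9) and returns to the route at 20.
   - Wittig reaction of 14 with commercial 4-(tert-butyldimethylsilyloxy)benzaldehyde should give the silyl-protected bis-stilbene F1.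
   - Diimide under the conditions of step 10 should give the silyl-protected bis(bibenzyl) F2.
   - TBAF in THF should free the para-linked phenol and give the monophenol F3.
   - CuI, N,N-dimethylglycine and Cs2CO3 in dioxane at 100 °C under high dilution should let this phenoxide displace one of the two equivalent bromines ortho to the MOM ether, giving the MOM-protected bromo macrocycle F4.
   - HCl in MeOH should then give the bromophenol macrocycle F5.
   - Hydrogenolysis under the conditions of step 13 removes the last bromine and gives 20.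

2. Step 10. Diimide disproportionates faster than it reduces conjugated, aryl-flanked alkenes, so one of the two stilbenes may stay partly unsaturated and give mixtures that are hard to separate. The fallback replaces transfer hydrogenation by homogeneous catalytic hydrogenation with Wilkinson's catalyst (RhCl(PPh3)3, H2, benzene/EtOH), which saturates disubstituted alkenes without hydrogenolysing aryl halides. It sets out from 15 and returns at 16; no new compound is made (F0).

3. Step 13. Hydrodechlorination may stall at the two chlorines that flank the diaryl ether oxygen, leaving partly dehalogenated material as halide accumulates on the catalyst surface. The fallback replaces surface hydrogenolysis by homogeneous palladium(0) hydrodehalogenation through oxidative addition and hydride transfer from an alkoxide (Pd(OAc)2, a bulky N-heterocyclic carbene or biarylphosphine ligand, NaOtBu, iPrOH, 80 °C). It sets out from 19 and returns at 20; no new compound is made (F0).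

**Further compounds**

F1 | step 12 | 1-[2-[4-(tert-butyldimethylsilyloxy)phenyl]ethenyl]-2-[3-[2-[3,5-dibromo-4-(methoxymethoxy)phenyl]ethenyl]phenoxy]-3-methoxybenzene (E/Z mixture) | COc1cccc(C=Cc2ccc(O[Si](C)(C)C(C)(C)C)cc2)c1Oc1cccc(C=Cc2cc(Br)c(OCOC)c(Br)c2)c1
F2 | step 12 | 1-[2-[4-(tert-butyldimethylsilyloxy)phenyl]ethyl]-2-[3-[2-[3,5-dibromo-4-(methoxymethoxy)phenyl]ethyl]phenoxy]-3-methoxybenzene | COc1cccc(CCc2ccc(O[Si](C)(C)C(C)(C)C)cc2)c1Oc1cccc(CCc2cc(Br)c(OCOC)c(Br)c2)c1
F3 | step 12 | 4-[2-[2-[3-[2-[3,5-dibromo-4-(methoxymethoxy)phenyl]ethyl]phenoxy]-3-methoxyphenyl]ethyl]phenol | COc1cccc(CCc2ccc(O)cc2)c1Oc1cccc(CCc2cc(Br)c(OCOC)c(Br)c2)c1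
F4 | step 12 | MOM-protected bromo macrocycle (ring C 3-bromo-4-(methoxymethoxy)-5-aryloxy, ring D unsubstituted) | COc1cccc2c1Oc1cccc(c1)CCc1cc(Br)c(OCOC)c(c1)Oc1ccc(cc1)CC2
F5 | step 12 | bromophenol macrocycle (ring C 3-bromo-4-hydroxy-5-aryloxy, ring D unsubstituted) | COc1cccc2c1Oc1cccc(c1)CCc1cc(Br)c(O)c(c1)Oc1ccc(cc1)CC2
F0 | step 10 | none | none
F0 | step 13 | none | none
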